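The route rests on making ring C last, by benzannulation onto the ring B oxygen: ring C carbons C3–C6, with the C4 bromine, come from 5-bromo-2-pyrone and C1–C2 from an oxygen-bound silylalkyne. One Diels–Alder/CO2-extrusion operation forms the C1–C6 and C2–C3 bonds, delivers ring C already aromatic and fixes bromine para to oxygen and silicon at C2, the carbon later turned into C–I. The precursor is the trimethylsilylethynyl ether of the fully brominated ring A–B phenol, ring A carrying a dioxolane-masked formyl group as latent phenol; it is assembled from 4,5-dibromocatechol without any alkyllithium, so no aryl bromide is exchanged.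

Key step: step 7

Remark: the target is drawn as the free aryl hydrogen sulfate, so the route ends at that acid form, liberated cold from its pyridinium salt on an acid resin; 4,5-dibromocatechol and the trivinylboroxine–pyridine complex are taken as purchasable.

Step 1
Reactants: 1 4,5-dibromocatechol (2 equiv); 2 3,5-dibromo-2-fluorobenzaldehyde
Product: 3 3,5-dibromo-2-(4,5-dibromo-2-hydroxyphenoxy)benzaldehyde
Conditions: K2CO3, DMF, 80 °C, N2
Reagents that add atoms: none
Why: Nucleophilic aromatic substitution (SNAr), in which the ortho formyl group stabilises the Meisenheimer adduct so that only fluoride is displaced, the symmetrical diol gives the same ether from either oxygen, and its excess should hold the reaction at mono-arylation.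

Step 2
Reactants: 3 3,5-dibromo-2-(4,5-dibromo-2-hydroxyphenoxy)benzaldehyde
Product: 4 3,5-dibromo-2-(3,4,5-tribromo-2-hydroxyphenoxy)benzaldehyde
Conditions: Br2 (1.05 equiv), AcOH, rt
Reagents that add atoms: bromine, BrBr
Why: Electrophilic aromatic bromination, in which the free hydroxyl is the dominant director on ring B and its only open ortho/para site is C3, so one equivalent of bromine should complete the 3,4,5-tribromo pattern while the formyl-deactivated ring A stays untouched.

Step 3
Reactants: 4 3,5-dibromo-2-(3,4,5-tribromo-2-hydroxyphenoxy)benzaldehyde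
Product: 5 2-[3,5-dibromo-2-(3,4,5-tribromo-2-hydroxyphenoxy)phenyl]-1,3-dioxolane
Conditions: HOCH2CH2OH, p-TsOH (cat.), PhMe, reflux, Dean–Stark
Reagents that add atoms: ethylene glycol, OCCO
Why: Acid-catalysed acetalisation with azeotropic removal of water, which masks the carbonyl against the later amide base and removes the SNAr activation of ring A C2, so that ring A cannot migrate between the two ring B oxygens (Smiles rearrangement) once the phenoxide is formed.

Step 4
Reactants: 5 2-[3,5-dibromo-2-(3,4,5-tribromo-2-hydroxyphenoxy)phenyl]-1,3-dioxolane; 6 2,4,6-trivinylcyclotriboroxane–pyridine complex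
Product: 7 2-{3,5-dibromo-2-[3,4,5-tribromo-2-(ethenyloxy)phenoxy]phenyl}-1,3-dioxolane
Conditions: Cu(OAc)2 (2 equiv), pyridine, 4 Å MS, CH2Cl2, rt
Reagents that add atoms: none
Why: Chan–Lam-type copper-mediated O-vinylation, in which the phenoxide and a boron-derived vinyl group are joined on copper at room temperature, conditions that leave aryl bromides and the acetal alone.

Step 5
Reactants: 7 2-{3,5-dibromo-2-[3,4,5-tribromo-2-(ethenyloxy)phenoxy]phenyl}-1,3-dioxolane
Product: 10 2-[3,5-dibromo-2-(3,4,5-tribromo-2-{[(trimethylsilyl)ethynyl]oxy}phenoxy)phenyl]-1,3-dioxolane, via dibromoethyl ether 8 (not isolated), via lithium acetylide 9 (not isolated)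
Conditions: Br2 (1.0 equiv), CH2Cl2, −78 °C; then LiN(SiMe3)2 (3.5 equiv), THF, −78 °C → rt; then TMSCl, −78 °C → rt
Reagents that add atoms: chlorotrimethylsilane, C[Si](C)(C)Cl
Why: Bromine addition to the enol ether followed by twofold base-induced dehydrobromination (the classical route to aryloxyacetylenes) should give the terminal ynol ether, which a third equivalent of the non-nucleophilic silylamide deprotonates to acetylide 9 for C-silylation by TMSCl, the amide base neither exchanging nor metalating the aryl bromides as an alkyllithium would.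

Step 6
Reactants: 11 coumalic acid
Product: 12 5-bromo-2H-pyran-2-one
Conditions: NBS (1.1 equiv), LiOAc (cat.), MeCN–H2O, rt
Reagents that add atoms: N-bromosuccinimide, O=C1CCC(=O)N1Br
Why: Hunsdiecker-type bromodecarboxylation, in which NBS attacks the enol-ether-like C5 ipso to the carboxylate and CO2 is lost, a single equivalent of NBS limiting further bromination at C3.

Step 7
Reactants: 10 2-[3,5-dibromo-2-(3,4,5-tribromo-2-{[(trimethylsilyl)ethynyl]oxy}phenoxy)phenyl]-1,3-dioxolane; 12 5-bromo-2H-pyran-2-one (3 equiv)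
Product: 14 2-[3,5-dibromo-2-{3,4,5-tribromo-2-[4-bromo-2-(trimethylsilyl)phenoxy]phenoxy}phenyl]-1,3-dioxolane, via bridged lactone 13 (not isolated)
Conditions: BHT (cat.), PhMe, 150 °C, sealed tube
Reagents that add atoms: none
Why: The pyrone diene (C3–C6) and the ynol ether triple bond undergo intermolecular [4+2] cycloaddition to bridged lactone 13, which expels CO2 by retro-[4+2] and is then already a benzene ring, so no oxidation is required. The closest known reaction type is the thermal Diels–Alder/decarboxylation benzannulation of 2-pyrones with silyl-, boryl- and heteroatom-substituted alkynes. Ring C is closed by cycloaddition, both new bonds (ring C C1–C6 and C2–C3) arising in one suprafacial event and not by cyclisation of a tethered chain. No stereocentre remains, because the two bridgehead centres of racemic 13 disappear with the loss of CO2. The step needs regioselectivity: the oxygen lone pair makes the silyl-bearing alkyne carbon the nucleophilic terminus, which should bond to the electrophilic pyrone C6, while the oxygen-bearing carbon, whose developing positive charge is stabilised by oxygen and by the beta C–Si bond, bonds to C3, which places bromine para to oxygen and silicon at C2. Excess pyrone, a radical inhibitor and acid-free glassware protect the acid-sensitive ynol ether and acetal at this temperature.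

Step 8
Reactants: 14 2-[3,5-dibromo-2-{3,4,5-tribromo-2-[4-bromo-2-(trimethylsilyl)phenoxy]phenoxy}phenyl]-1,3-dioxolane
Product: 16 3,5-dibromo-2-[3,4,5-tribromo-2-(4-bromo-2-iodophenoxy)phenoxy]benzaldehyde, via iodo acetal 15 (not isolated)
Conditions: ICl (1.1 equiv), CH2Cl2, −78 → 0 °C; aq. Na2S2O3; then 2 M HCl, THF, 40 °C
Reagents that add atoms: iodine monochloride, ClI; water, O
Why: Electrophilic ipso-iododesilylation, in which iodine attacks the silyl-bearing carbon ortho to the ether oxygen (the para site being blocked by bromine) and the beta-silyl-stabilised arenium ion loses TMSCl, after which aqueous acid hydrolyses the dioxolane, iodination coming first so that acid cannot protodesilylate ring C.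

Step 9
Reactants: 16 3,5-dibromo-2-[3,4,5-tribromo-2-(4-bromo-2-iodophenoxy)phenoxy]benzaldehyde
Product: 18 3,5-dibromo-2-[3,4,5-tribromo-2-(4-bromo-2-iodophenoxy)phenoxy]phenol, via aryl formate 17 (not isolated)
Conditions: mCPBA, NaHCO3, CH2Cl2, rt; then K2CO3 (cat.), MeOH, rt
Reagents that add atoms: 3-chloroperoxybenzoic acid (mCPBA), O=C(OO)c1cccc(Cl)c1
Why: Dakin-type Baeyer–Villiger oxidation, in which the peracid adds to the formyl group and the aryl group, made able to migrate by its ortho aryloxy donor, shifts to oxygen to give formate 17, which mild methanolysis cleaves to the phenol, a sequence established for brominated 2-aryloxybenzaldehydes.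

Step 10
Reactants: 18 3,5-dibromo-2-[3,4,5-tribromo-2-(4-bromo-2-iodophenoxy)phenoxy]phenol
Product: 19 3,5-dibromo-2-[3,4,5-tribromo-2-(4-bromo-2-iodophenoxy)phenoxy]phenyl hydrogen sulfate (bromoiesol B sulfate)
Conditions: SO3·pyridine, pyridine, rt; then sulfonic acid cation-exchange resin (H+ form), MeOH–H2O, 0 °C
Reagents that add atoms: sulfur trioxide–pyridine complex, O=S(=O)([O-])[n+]1ccccc1
Why: O-Sulfation of the phenol by the sulfur trioxide–pyridine complex should give the pyridinium aryl sulfate, and brief cold contact with the acid resin exchanges pyridinium for a proton without hydrolysing the sulfate ester.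

Compound list
1 | 4,5-dibromocatechol (4,5-dibromobenzene-1,2-diol) | Oc1cc(Br)c(Br)cc1O | starting material
2 | 3,5-dibromo-2-fluorobenzaldehyde | O=Cc1cc(Br)cc(Br)c1F | starting material
3 | 3,5-dibromo-2-(4,5-dibromo-2-hydroxyphenoxy)benzaldehyde | O=Cc1cc(Br)cc(Br)c1Oc1cc(Br)c(Br)cc1O | intermediate
4 | 3,5-dibromo-2-(3,4,5-tribromo-2-hydroxyphenoxy)benzaldehyde | O=Cc1cc(Br)cc(Br)c1Oc1cc(Br)c(Br)c(Br)c1O | intermediate
5 | 2-[3,5-dibromo-2-(3,4,5-tribromo-2-hydroxyphenoxy)phenyl]-1,3-dioxolane | C1COC(O1)c1cc(Br)cc(Br)c1Oc1cc(Br)c(Br)c(Br)c1O | intermediate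
6 | 2,4,6-trivinylcyclotriboroxane–pyridine complex | C=CB1OB(C=C)OB(C=C)O1.c1ccncc1 | starting material
7 | 2-{3,5-dibromo-2-[3,4,5-tribromo-2-(ethenyloxy)phenoxy]phenyl}-1,3-dioxolane | C1COC(O1)c1cc(Br)cc(Br)c1Oc1cc(Br)c(Br)c(Br)c1OC=C | intermediate
8 | 2-{3,5-dibromo-2-[3,4,5-tribromo-2-(1,2-dibromoethoxy)phenoxy]phenyl}-1,3-dioxolane (racemic) | C1COC(O1)c1cc(Br)cc(Br)c1Oc1cc(Br)c(Br)c(Br)c1OC(Br)CBr | intermediate
9 | lithium acetylide of 2-{3,5-dibromo-2-[3,4,5-tribromo-2-(ethynyloxy)phenoxy]phenyl}-1,3-dioxolane | C1COC(O1)c1cc(Br)cc(Br)c1Oc1cc(Br)c(Br)c(Br)c1OC#C[Li] | intermediate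
10 | 2-[3,5-dibromo-2-(3,4,5-tribromo-2-{[(trimethylsilyl)ethynyl]oxy}phenoxy)phenyl]-1,3-dioxolane | C1COC(O1)c1cc(Br)cc(Br)c1Oc1cc(Br)c(Br)c(Br)c1OC#C[Si](C)(C)C | intermediate
11 | coumalic acid (2-oxo-2H-pyran-5-carboxylic acid) | O=C(O)c1ccc(=O)oc1 | starting material
12 | 5-bromo-2H-pyran-2-one | O=c1ccc(Br)co1 | intermediate
13 | 7-bromo-5-aryloxy-6-(trimethylsilyl)-2-oxabicyclo[2.2.2]octa-5,7-dien-3-one, aryl being the ring A–B unit of 10 (racemic, bridgeheads not assigned) | O=C1OC2C(Br)=CC1C(Oc1c(Br)c(Br)c(Br)cc1Oc1c(Br)cc(Br)cc1C1OCCO1)=C2[Si](C)(C)C | intermediate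
14 | 2-[3,5-dibromo-2-{3,4,5-tribromo-2-[4-bromo-2-(trimethylsilyl)phenoxy]phenoxy}phenyl]-1,3-dioxolane | C1COC(O1)c1cc(Br)cc(Br)c1Oc1cc(Br)c(Br)c(Br)c1Oc1ccc(Br)cc1[Si](C)(C)C | intermediate
15 | 2-{3,5-dibromo-2-[3,4,5-tribromo-2-(4-bromo-2-iodophenoxy)phenoxy]phenyl}-1,3-dioxolane | C1COC(O1)c1cc(Br)cc(Br)c1Oc1cc(Br)c(Br)c(Br)c1Oc1ccc(Br)cc1I | intermediate
16 | 3,5-dibromo-2-[3,4,5-tribromo-2-(4-bromo-2-iodophenoxy)phenoxy]benzaldehyde | O=Cc1cc(Br)cc(Br)c1Oc1cc(Br)c(Br)c(Br)c1Oc1ccc(Br)cc1I | intermediate
17 | 3,5-dibromo-2-[3,4,5-tribromo-2-(4-bromo-2-iodophenoxy)phenoxy]phenyl formate | O=COc1cc(Br)cc(Br)c1Oc1cc(Br)c(Br)c(Br)c1Oc1ccc(Br)cc1I | intermediate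
18 | 3,5-dibromo-2-[3,4,5-tribromo-2-(4-bromo-2-iodophenoxy)phenoxy]phenol | Oc1cc(Br)cc(Br)c1Oc1cc(Br)c(Br)c(Br)c1Oc1ccc(Br)cc1I | intermediate
19 | 3,5-dibromo-2-[3,4,5-tribromo-2-(4-bromo-2-iodophenoxy)phenoxy]phenyl hydrogen sulfate (bromoiesol B sulfate) | O=S(=O)(O)Oc1cc(Br)cc(Br)c1Oc1cc(Br)c(Br)c(Br)c1Oc1ccc(Br)cc1I | target

Total step count: 10. Longest linear sequence: 9 steps (steps 1–5 and 7–10); the pyrone branch is step 6 alone.

Steps most likely to fail

Step 7. The cycloaddition may be outpaced by thermal decay of the ynol ether or self-reaction of the pyrone, and the bulky silyl group may erode the head-to-tail orientation so that bromine ends up meta to the ether oxygen. The fallback builds the ring C ether by classical substitution chemistry and sets out from phenol 5. SNAr of its phenoxide on 4-bromo-1-fluoro-2-nitrobenzene (K2CO3, DMF, 60 °C) should give the 2-nitrophenyl ether F1. Reduction with Fe and NH4Cl in EtOH–H2O gives the aniline F2. Anhydrous diazotisation with NOBF4 in MeCN at −20 °C gives the diazonium tetrafluoroborate F3 with the acetal intact, and KI then replaces the diazonium group by iodine (Sandmeyer-type iodination). This gives iodo acetal 15, where the route is rejoined for the acid hydrolysis of step 8.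

Step 5. The polybromoaryloxide may be expelled from metalated halovinyl intermediates, the amide may substitute at the alpha-bromo ether before elimination, or the second dehydrobromination may stall. The fallback sets out from vinyl ether 7 and stages the sequence with a base matched to each event. Bromine addition gives 8, and triethylamine at 0 °C should convert it to the (Z)-2-bromovinyl ether F4, which is isolated. KOtBu in THF at −20 °C effects anti elimination to the terminal ethynyl ether F5. C-Silylation without strong base, through a catalytic zinc acetylide (Zn(OTf)2 cat., Et3N, TMSOTf, CH2Cl2, rt), returns to 10.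

Step 9. On the electron-poor ring A, hydrogen may migrate in the Criegee intermediate instead of the aryl group, giving the benzoic acid, or the peracid may oxidise the ring C iodine. The fallback avoids peracid and sets out from aldehyde 16. Pinnick oxidation (NaClO2, NaH2PO4, 2-methyl-2-butene, t-BuOH–H2O) gives the benzoic acid F6, which is also the product of the unwanted migration. Diphenylphosphoryl azide and Et3N in PhMe give the acyl azide F7, which on warming to 80 °C undergoes Curtius rearrangement to the isocyanate F8; aqueous NaOH in THF then hydrolyses it to the aniline F9. Diazotisation (NaNO2, H2SO4, AcOH, 0 °C) gives the diazonium hydrogensulfate F10, which is hydrolysed in hot dilute H2SO4 without copper, so that radical closure onto ring B is not invited. This returns to phenol 18.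

Further compounds
F1 | step 7 | 2-{3,5-dibromo-2-[3,4,5-tribromo-2-(4-bromo-2-nitrophenoxy)phenoxy]phenyl}-1,3-dioxolane | C1COC(O1)c1cc(Br)cc(Br)c1Oc1cc(Br)c(Br)c(Br)c1Oc1ccc(Br)cc1[N+](=O)[O-]
F2 | step 7 | 5-bromo-2-{2,3,4-tribromo-6-[2,4-dibromo-6-(1,3-dioxolan-2-yl)phenoxy]phenoxy}aniline | C1COC(O1)c1cc(Br)cc(Br)c1Oc1cc(Br)c(Br)c(Br)c1Oc1ccc(Br)cc1N
F3 | step 7 | 5-bromo-2-{2,3,4-tribromo-6-[2,4-dibromo-6-(1,3-dioxolan-2-yl)phenoxy]phenoxy}benzenediazonium tetrafluoroborate | C1COC(O1)c1cc(Br)cc(Br)c1Oc1cc(Br)c(Br)c(Br)c1Oc1ccc(Br)cc1[N+]#N.F[B-](F)(F)F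
F4 | step 5 | 2-{3,5-dibromo-2-[3,4,5-tribromo-2-{[(Z)-2-bromoethenyl]oxy}phenoxy]phenyl}-1,3-dioxolane | C1COC(O1)c1cc(Br)cc(Br)c1Oc1cc(Br)c(Br)c(Br)c1O/C=C\Br
F5 | step 5 | 2-{3,5-dibromo-2-[3,4,5-tribromo-2-(ethynyloxy)phenoxy]phenyl}-1,3-dioxolane | C1COC(O1)c1cc(Br)cc(Br)c1Oc1cc(Br)c(Br)c(Br)c1OC#C
F6 | step 9 | 3,5-dibromo-2-[3,4,5-tribromo-2-(4-bromo-2-iodophenoxy)phenoxy]benzoic acid | O=C(O)c1cc(Br)cc(Br)c1Oc1cc(Br)c(Br)c(Br)c1Oc1ccc(Br)cc1I
F7 | step 9 | 3,5-dibromo-2-[3,4,5-tribromo-2-(4-bromo-2-iodophenoxy)phenoxy]benzoyl azide | [N-]=[N+]=NC(=O)c1cc(Br)cc(Br)c1Oc1cc(Br)c(Br)c(Br)c1Oc1ccc(Br)cc1I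
F8 | step 9 | 3,5-dibromo-2-[3,4,5-tribromo-2-(4-bromo-2-iodophenoxy)phenoxy]phenyl isocyanate | O=C=Nc1cc(Br)cc(Br)c1Oc1cc(Br)c(Br)c(Br)c1Oc1ccc(Br)cc1I
F9 | step 9 | 3,5-dibromo-2-[3,4,5-tribromo-2-(4-bromo-2-iodophenoxy)phenoxy]aniline | Nc1cc(Br)cc(Br)c1Oc1cc(Br)c(Br)c(Br)c1Oc1ccc(Br)cc1I
F10 | step 9 | 3,5-dibromo-2-[3,4,5-tribromo-2-(4-bromo-2-iodophenoxy)phenoxy]benzenediazonium hydrogensulfate | N#[N+]c1cc(Br)cc(Br)c1Oc1cc(Br)c(Br)c(Br)c1Oc1ccc(Br)cc1I.OS(=O)(=O)[O-]
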